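**Plan**

- Retrosynthesis: the two silyl ethers come off last. The furan O–C2 bond is cut back to a 2-morpholinochromone and the 2'-hydroxyl of a hydroquinone, which comes from the 4-methoxyphenol through the quinone. Ring B is then cut at C5'–C6', C1'–C2' and C2'–C3' into a chromium carbene, a terminal alkyne and one CO.
- Enabling feature: ring B (C1'–C6', C1' on chromone C3) carries oxygen on C2' and C5', para to each other, and shares C3'–C4' with the diol pyran, whose ring oxygen sits on C4' next to C5'. This is the pattern that an alkoxy(dihydropyran-6-yl)carbene, an alkyne and CO assemble.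
- Forward order: ring C is closed on ring A, then the chromene ring, then the C3 alkyne. Separately the dihydropyran is made from tartrate and turned into its carbene. Ring B follows by benzannulation, and the furan ring closes last.
- Stereochemistry: C3 and C4 of the diol pyran (3R,4S, trans) are the two carbinol carbons of L-tartaric acid (2R,3R), carried through unchanged. No step creates a stereocentre.

Key step: step 20

Remark: acetonide 1 is taken as a purchasable form of L-tartrate; chromone locants are O1, C2, C3, C4 (C=O), C5–C8, ring B is C1'–C6', and the diol pyran is numbered as a chroman; carbonyl ligands on chromium are written Cr=C=O in SMILES and the hexahapto chromium–arene bond of 28 and F1 is not drawn.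

**Carbene branch (from tartrate)**

Step 1
Reactants: 1 dimethyl (4R,5R)-2,2-dimethyl-1,3-dioxolane-4,5-dicarboxylate (acetonide of dimethyl L-tartrate)
Product: 2 (4R,5R)-5-(methoxycarbonyl)-2,2-dimethyl-1,3-dioxolane-4-carboxylic acid
Conditions: KOH (1.0 equiv), MeOH, 0 °C to rt; then cold aq. HCl to pH 3
Reagents that add atoms: potassium hydroxide [K+].[OH-]
Why: Monosaponification of a C2-symmetric diester, in which the two esters are equivalent and the carboxylate formed resists a second attack; the stereocentres are not involved.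

Step 2
Reactants: 2 monoacid monoester
Product: 3 methyl (4R,5S)-5-(hydroxymethyl)-2,2-dimethyl-1,3-dioxolane-4-carboxylate
Conditions: BH3·SMe2, THF, 0 °C to rt; MeOH quench
Reagents that add atoms: none
Why: Chemoselective borane reduction of a carboxylic acid beside an ester, through the acyloxyborane.

Step 3
Reactants: 3 hydroxy ester
Product: 4 methyl (4R,5R)-5-formyl-2,2-dimethyl-1,3-dioxolane-4-carboxylate
Conditions: TEMPO (10 mol %), PhI(OAc)2, CH2Cl2, rt
Reagents that add atoms: none
Why: Oxoammonium (TEMPO) oxidation of a primary alcohol stops at the aldehyde and should not epimerise the alkoxy-bearing carbon.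

Step 4
Reactants: 4 aldehyde ester
Product: 5 methyl (4R,5S)-5-ethynyl-2,2-dimethyl-1,3-dioxolane-4-carboxylate
Conditions: dimethyl (1-diazo-2-oxopropyl)phosphonate, K2CO3, MeOH, 0 °C to rt
Reagents that add atoms: dimethyl (1-diazo-2-oxopropyl)phosphonate CC(=O)C(=[N+]=[N-])P(=O)(OC)OC
Why: Ohira–Bestmann homologation of an aldehyde to a terminal alkyne; the trans-dioxolane is the more stable diastereomer, so the mild base should not erode either centre, and the methyl ester is unchanged in methanol.

Step 5
Reactants: 5 alkynyl acetonide ester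
Product: 6 methyl (2R,3S)-2,3-dihydroxypent-4-ynoate
Conditions: TsOH·H2O (10 mol %), MeOH, 50 °C
Reagents that add atoms: none
Why: Acid-catalysed acetal exchange with methanol frees the diol, so that the silyl groups needed for the later C-lithiation can be put on.

Step 6
Reactants: 6 diol ester
Product: 7 methyl (2R,3S)-2,3-bis(triisopropylsilyloxy)pent-4-ynoate
Conditions: TIPSOTf (3 equiv), 2,6-lutidine, CH2Cl2, 0 to 40 °C
Reagents that add atoms: triisopropylsilyl trifluoromethanesulfonate CC(C)[Si](C(C)C)(C(C)C)OS(=O)(=O)C(F)(F)F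
Why: Silylation of both secondary alcohols with the silyl triflate; triisopropylsilyl is chosen because it survives tert-butyllithium without competing deprotonation at silicon-bound methyl groups.

Step 7
Reactants: 7 bis-silyl alkynyl ester
Product: 9 (3R,4S)-2-methyl-3,4-bis(triisopropylsilyloxy)hex-5-yn-2-ol, via methyl ketone 8 (not isolated)
Conditions: MeMgBr (4 equiv), THF, 0 °C to rt; aq. NH4Cl
Reagents that add atoms: methylmagnesium bromide C[Mg]Br
Why: Double Grignard addition to an ester through ketone 8 (the first equivalent only deprotonates the alkyne); addition should outrun enolisation, so the adjacent centre keeps its configuration.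

Step 8
Reactants: 9 tertiary alkynol
Product: 10 (3R,4S)-2,2-dimethyl-3,4-bis(triisopropylsilyloxy)-3,4-dihydro-2H-pyran
Conditions: W(CO)6 (25 mol %), Et3N, THF, hν (350 nm), 60 °C
Reagents that add atoms: none
Why: Tungsten-vinylidene endo-cycloisomerisation of a 4-alkyn-1-ol: the hydroxyl adds to the vinylidene α-carbon to give the six-membered enol ether, and the geminal methyl groups favour closure.

Step 9
Reactants: 10 silylated dihydropyran
Product: 13 pentacarbonyl{methoxy[(3R,4S)-2,2-dimethyl-3,4-bis(triisopropylsilyloxy)-3,4-dihydro-2H-pyran-6-yl]methylidene}chromium, via vinyllithium 11 (not isolated), via lithium acylchromate 12 (not isolated)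
Conditions: t-BuLi (2.5 equiv), THF, −78 to 0 °C; Cr(CO)6, THF, −78 °C to rt; solvent changed to CH2Cl2, MeOTf, 0 °C
Reagents that add atoms: chromium hexacarbonyl O=C=[Cr](=C=O)(=C=O)(=C=O)(=C=O)=C=O; methyl trifluoromethanesulfonate COS(=O)(=O)C(F)(F)F; tert-butyllithium [Li]C(C)(C)C (lithium in 11 and 12 only)
Why: Fischer carbene synthesis: C–H lithiation of the silyl-protected cyclic enol ether at C6, addition to a carbonyl ligand and O-methylation of the acylchromate, as practised on silylated glycals.

**Alkyne branch (from 2,6-dimethoxytoluene)**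

Step 10
Reactants: 14 2,6-dimethoxytoluene
Product: 16 3,5-dimethoxy-4-methylphenol, via arylboronate 15 (not isolated)
Conditions: [Ir(OMe)(cod)]2 (1.5 mol %), 4,4'-di-tert-butyl-2,2'-bipyridine, pinacolborane, THF, 80 °C; then Oxone, acetone/H2O, rt
Reagents that add atoms: potassium peroxymonosulfate (active part of Oxone) [K+].[O-]S(=O)(=O)OO; pinacolborane [H]B1OC(C)(C)C(C)(C)O1 (boryl group in 15 only)
Why: Sterically controlled iridium-catalysed C–H borylation goes to the only ring position without an ortho substituent (para to the methyl), and oxidation of the C–B bond gives the phenol that becomes the chromone oxygen O1.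

Step 11
Reactants: 16 3,5-dimethoxy-4-methylphenol
Product: 17 1-(6-hydroxy-2,4-dimethoxy-3-methylphenyl)ethan-1-one
Conditions: AcOH, BF3·OEt2, 90 °C; aq. NaOAc work-up
Reagents that add atoms: acetic acid CC(=O)O
Why: Friedel–Crafts acylation ortho to the free phenol (the two open positions are equivalent), so the only free hydroxyl now flanks the acetyl group and the later ring closure cannot go to the wrong oxygen.

Step 12
Reactants: 17 o-hydroxyacetophenone; 18 4-morpholinecarbonyl chloride
Product: 19 1-(6-hydroxy-2,4-dimethoxy-3-methylphenyl)-3-(morpholin-4-yl)propane-1,3-dione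
Conditions: LiHMDS (3.2 equiv), THF, −78 to 0 °C; then 18, −78 °C to rt; aq. NH4Cl
Reagents that add atoms: none
Why: Claisen-type C-carbamoylation of the ketone enolate within the phenoxide–enolate dianion (the carbamoyl Baker–Venkataraman manifold) gives the β-ketoamide.

Step 13
Reactants: 19 β-ketoamide
Product: 20 5,7-dimethoxy-6-methyl-2-(morpholin-4-yl)-4H-chromen-4-one
Conditions: Tf2O, CH2Cl2, 0 °C to rt; then MeOH, aq. NaHCO3
Reagents that add atoms: none
Why: Cyclodehydration of a salicyloylacetamide: triflic anhydride activates the amide carbonyl, the single phenol adds and triflate leaves, closing ring C with O1 on the carbon para to the ring methyl.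

Step 14
Reactants: 20 dimethoxy chromone
Product: 21 5,7-dihydroxy-6-methyl-2-(morpholin-4-yl)-4H-chromen-4-one
Conditions: BBr3 (5 equiv), CH2Cl2, −78 °C to rt; MeOH, H2O
Reagents that add atoms: none
Why: Lewis-acid cleavage of both aryl methyl ethers (the peri 5-OMe first, by chelation); aryl methyl ethers react much faster than the dialkyl ether of morpholine.

Step 15
Reactants: 21 dihydroxy chromone; 22 3-chloro-3-methylbut-1-yne
Product: 23 5-hydroxy-6-methyl-7-(2-methylbut-3-yn-2-yloxy)-2-(morpholin-4-yl)-4H-chromen-4-one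
Conditions: 22 (3 equiv), K2CO3, KI, CuI (10 mol %), acetone, 60 °C
Reagents that add atoms: none
Why: Copper-assisted O-alkylation of the more acidic, non-chelated 7-hydroxyl with the tertiary propargylic chloride; the 5-hydroxyl is held in its hydrogen bond to the carbonyl.

Step 16
Reactants: 23 aryl propargyl ether
Product: 24 5-hydroxy-6,8,8-trimethyl-2-(morpholin-4-yl)pyrano[2,3-h]chromen-4-one (angular 2,2-dimethylchromene fused at C7–C8 of the chromone, pyran oxygen on C7)
Conditions: N,N-diethylaniline, 180 °C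
Reagents that add atoms: none
Why: Aromatic propargyl Claisen rearrangement to C8 (C6 carries the methyl), then enolisation, 1,5-hydrogen shift and 6π oxa-electrocyclisation give the chromene.

Step 17
Reactants: 24 pyranochromone
Product: 25 5-hydroxy-3-iodo-6,8,8-trimethyl-2-(morpholin-4-yl)pyrano[2,3-h]chromen-4-one
Conditions: NIS (1.05 equiv), CH2Cl2, 0 °C, dark
Reagents that add atoms: N-iodosuccinimide O=C1CCC(=O)N1I
Why: Electrophilic iodination at C3, the nucleophilic α-carbon of the enaminone; ring A is fully substituted and one equivalent in the cold should spare the chromene double bond.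

Step 18
Reactants: 25 3-iodochromone
Product: 26 5-hydroxy-6,8,8-trimethyl-2-(morpholin-4-yl)-3-[(trimethylsilyl)ethynyl]pyrano[2,3-h]chromen-4-one
Conditions: ethynyltrimethylsilane, Pd(PPh3)2Cl2 (5 mol %), CuI (10 mol %), Et3N, THF, 50 °C
Reagents that add atoms: ethynyltrimethylsilane C#C[Si](C)(C)C
Why: Sonogashira coupling of the alkenyl iodide with the silyl acetylene.

Step 19
Reactants: 26 silyl alkyne
Product: 27 3-ethynyl-5-hydroxy-6,8,8-trimethyl-2-(morpholin-4-yl)pyrano[2,3-h]chromen-4-one
Conditions: K2CO3 (cat.), MeOH/THF, rt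
Reagents that add atoms: none
Why: Carbonate-catalysed methanolysis of the alkynyl C–Si bond frees the terminal alkyne.

**Union and completion**

Step 20
Reactants: 13 chromium methoxy(dihydropyranyl)carbene; 27 3-ethynyl-2-morpholinochromone
Product: 29 3-[(3R,4S)-5-hydroxy-8-methoxy-2,2-dimethyl-3,4-bis(triisopropylsilyloxy)chroman-6-yl]-5-hydroxy-6,8,8-trimethyl-2-(morpholin-4-yl)pyrano[2,3-h]chromen-4-one, via tricarbonylchromium arene complex 28 (not isolated)
Conditions: 13 (1.3 equiv), THF (0.05 M), 55 °C, argon; then air, daylight, rt; Et3N-washed silica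
Reagents that add atoms: none
Why: Thermal loss of one carbonyl ligand from 13 lets the terminal alkyne of 27 insert into the Cr=C bond to a vinylcarbene, and migration of a carbonyl ligand then gives a chromium-bound dienylketene made of the pyran C5=C6 bond, the former carbene carbon, the two alkyne carbons and the ketene carbon. This is the Dötz benzannulation, and its closest precedent is the reaction of dihydropyranyl and glycal-derived methoxycarbene chromium complexes with terminal alkynes to give chroman-type 4-methoxyphenols. Ring B closes by 6π electrocyclisation of the dienylketene (bond from pyran C5 to the ketene carbon, the future C3'–C2'), and the cyclohexadienone enolises to the phenol, which is held on Cr(CO)3 as 28 and set free by air. No stereocentre is formed, and the two silyloxy carbons are spectators because nothing in the neutral medium ionises or deprotonates them. The step needs regioselective insertion, which the steric rule of the reaction supplies: the unsubstituted alkyne carbon bonds to the carbene carbon, so the chromonyl group ends on C1' next to the new hydroxyl carbon C2' and the hydrogen on C6' next to the methoxy carbon C5'. It also needs phenol formation in preference to five-membered-ring closure and no attack on the spectators, which the alkenyl (not aryl) carbene, the donor solvent, the much faster reaction of alkynes than of the chromene alkene and the weak nucleophilicity of the hydrogen-bonded 5-OH and the enaminone nitrogen should secure.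

Step 21
Reactants: 29 4-methoxyphenol
Product: 30 (3R,4S)-6-[5-hydroxy-6,8,8-trimethyl-2-(morpholin-4-yl)-4-oxopyrano[2,3-h]chromen-3-yl]-2,2-dimethyl-3,4-bis(triisopropylsilyloxy)-3,4-dihydro-2H-chromene-5,8-dione
Conditions: PhI(OAc)2 (1.1 equiv), MeCN/H2O (3:1), 0 °C
Reagents that add atoms: water O
Why: Oxidative demethylation of a 4-methoxyphenol by trivalent iodine (the free 2'-OH binds iodine, water adds at C5' and methanol is lost); the hydrogen-bonded ring A phenol and the chromene are far harder to oxidise, and crude 29 is used at once so that the furan cannot close while the methyl is still in place.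

Step 22
Reactants: 30 quinone
Product: 32 bis(triisopropylsilyl) ether of the target (furan closed between O2' and chromone C2 with 5-OH and 5'-OH free), via hydroquinone 31 (not isolated)
Conditions: Na2S2O4, THF/H2O, rt, argon; organic phase then AcOH, 60 °C
Reagents that add atoms: none
Why: Dithionite reduces the quinone, and in warm acetic acid the 2'-hydroxyl adds to C2 of the protonated enaminone (an amidinium carbon) and morpholine leaves as its acetate, a 5-exo addition–elimination of the kind known from acid hydrolysis of 2-aminochromones; the 5'-hydroxyl cannot reach C2.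

Step 23
Reactants: 32 bis-silyl ether
Product: 33 target, the coumaronochromone with 5-OH, 6-methyl and the 7,8-fused 2,2-dimethyl-2H-pyran on ring A and with 5'-OH and the 3',4'-fused (3R,4S)-3,4-dihydroxy-2,2-dimethylpyran on ring B
Conditions: TBAF (4 equiv), AcOH (4 equiv), THF, rt to 40 °C
Reagents that add atoms: none
Why: Fluoride cleavage of both secondary silyl ethers, buffered with acetic acid so that the benzylic carbinol and the vinylogous carbonate of the furan are not exposed to strong base.

**Compound list**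

1 | dimethyl (4R,5R)-2,2-dimethyl-1,3-dioxolane-4,5-dicarboxylate | COC(=O)[C@@H]1OC(C)(C)O[C@H]1C(=O)OC | starting material
2 | (4R,5R)-5-(methoxycarbonyl)-2,2-dimethyl-1,3-dioxolane-4-carboxylic acid | COC(=O)[C@@H]1OC(C)(C)O[C@H]1C(=O)O | intermediate
3 | methyl (4R,5S)-5-(hydroxymethyl)-2,2-dimethyl-1,3-dioxolane-4-carboxylate | COC(=O)[C@@H]1OC(C)(C)O[C@H]1CO | intermediate
4 | methyl (4R,5R)-5-formyl-2,2-dimethyl-1,3-dioxolane-4-carboxylate | COC(=O)[C@@H]1OC(C)(C)O[C@H]1C=O | intermediate
5 | methyl (4R,5S)-5-ethynyl-2,2-dimethyl-1,3-dioxolane-4-carboxylate | COC(=O)[C@@H]1OC(C)(C)O[C@H]1C#C | intermediate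
6 | methyl (2R,3S)-2,3-dihydroxypent-4-ynoate | COC(=O)[C@H](O)[C@@H](O)C#C | intermediate
7 | methyl (2R,3S)-2,3-bis(triisopropylsilyloxy)pent-4-ynoate | COC(=O)[C@H](O[Si](C(C)C)(C(C)C)C(C)C)[C@@H](O[Si](C(C)C)(C(C)C)C(C)C)C#C | intermediate
8 | (3R,4S)-3,4-bis(triisopropylsilyloxy)hex-5-yn-2-one | CC(=O)[C@H](O[Si](C(C)C)(C(C)C)C(C)C)[C@@H](O[Si](C(C)C)(C(C)C)C(C)C)C#C | intermediate (not isolated)
9 | (3R,4S)-2-methyl-3,4-bis(triisopropylsilyloxy)hex-5-yn-2-ol | CC(C)(O)[C@H](O[Si](C(C)C)(C(C)C)C(C)C)[C@@H](O[Si](C(C)C)(C(C)C)C(C)C)C#C | intermediate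
10 | (3R,4S)-2,2-dimethyl-3,4-bis(triisopropylsilyloxy)-3,4-dihydro-2H-pyran | C1=COC(C)(C)[C@H](O[Si](C(C)C)(C(C)C)C(C)C)[C@H]1O[Si](C(C)C)(C(C)C)C(C)C | intermediate
11 | 6-lithio derivative of 10 | C1=C([Li])OC(C)(C)[C@H](O[Si](C(C)C)(C(C)C)C(C)C)[C@H]1O[Si](C(C)C)(C(C)C)C(C)C | intermediate (not isolated)
12 | lithium pentacarbonyl(dihydropyran-6-ylcarbonyl)chromate from 11 | C1=C(C([O-])=[Cr](=C=O)(=C=O)(=C=O)(=C=O)=C=O)OC(C)(C)[C@H](O[Si](C(C)C)(C(C)C)C(C)C)[C@H]1O[Si](C(C)C)(C(C)C)C(C)C.[Li+] | intermediate (not isolated)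
13 | pentacarbonyl{methoxy[(3R,4S)-2,2-dimethyl-3,4-bis(triisopropylsilyloxy)-3,4-dihydro-2H-pyran-6-yl]methylidene}chromium | C1=C(C(OC)=[Cr](=C=O)(=C=O)(=C=O)(=C=O)=C=O)OC(C)(C)[C@H](O[Si](C(C)C)(C(C)C)C(C)C)[C@H]1O[Si](C(C)C)(C(C)C)C(C)C | intermediate
14 | 2,6-dimethoxytoluene | COc1cccc(OC)c1C | starting material
15 | 2-(3,5-dimethoxy-4-methylphenyl)-4,4,5,5-tetramethyl-1,3,2-dioxaborolane | COc1cc(B2OC(C)(C)C(C)(C)O2)cc(OC)c1C | intermediate (not isolated)
16 | 3,5-dimethoxy-4-methylphenol | COc1cc(O)cc(OC)c1C | intermediate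
17 | 1-(6-hydroxy-2,4-dimethoxy-3-methylphenyl)ethan-1-one | CC(=O)c1c(O)cc(OC)c(C)c1OC | intermediate
18 | 4-morpholinecarbonyl chloride | O=C(Cl)N1CCOCC1 | starting material
19 | 1-(6-hydroxy-2,4-dimethoxy-3-methylphenyl)-3-(morpholin-4-yl)propane-1,3-dione | O=C(CC(=O)N1CCOCC1)c1c(O)cc(OC)c(C)c1OC | intermediate
20 | 5,7-dimethoxy-6-methyl-2-(morpholin-4-yl)-4H-chromen-4-one | COc1cc2oc(N3CCOCC3)cc(=O)c2c(OC)c1C | intermediate
21 | 5,7-dihydroxy-6-methyl-2-(morpholin-4-yl)-4H-chromen-4-one | Cc1c(O)cc2oc(N3CCOCC3)cc(=O)c2c1O | intermediate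
22 | 3-chloro-3-methylbut-1-yne | C#CC(C)(C)Cl | starting material
23 | 5-hydroxy-6-methyl-7-(2-methylbut-3-yn-2-yloxy)-2-(morpholin-4-yl)-4H-chromen-4-one | C#CC(C)(C)Oc1cc2oc(N3CCOCC3)cc(=O)c2c(O)c1C | intermediate
24 | 5-hydroxy-6,8,8-trimethyl-2-(morpholin-4-yl)pyrano[2,3-h]chromen-4-one | O=c1cc(N2CCOCC2)oc2c1c(O)c(C)c1c2C=CC(C)(C)O1 | intermediate
25 | 5-hydroxy-3-iodo-6,8,8-trimethyl-2-(morpholin-4-yl)pyrano[2,3-h]chromen-4-one | O=c1c(I)c(N2CCOCC2)oc2c1c(O)c(C)c1c2C=CC(C)(C)O1 | intermediate
26 | 5-hydroxy-6,8,8-trimethyl-2-(morpholin-4-yl)-3-[(trimethylsilyl)ethynyl]pyrano[2,3-h]chromen-4-one | C[Si](C)(C)C#Cc1c(N2CCOCC2)oc2c(c1=O)c(O)c(C)c1c2C=CC(C)(C)O1 | intermediate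
27 | 3-ethynyl-5-hydroxy-6,8,8-trimethyl-2-(morpholin-4-yl)pyrano[2,3-h]chromen-4-one | C#Cc1c(N2CCOCC2)oc2c(c1=O)c(O)c(C)c1c2C=CC(C)(C)O1 | intermediate
28 | tricarbonylchromium complex of 29 (chromium on the new benzene ring) | Oc1c2c(c(OC)cc1-c1c(N3CCOCC3)oc3c(c1=O)c(O)c(C)c1c3C=CC(C)(C)O1)OC(C)(C)[C@H](O[Si](C(C)C)(C(C)C)C(C)C)[C@H]2O[Si](C(C)C)(C(C)C)C(C)C.O=C=[Cr](=C=O)=C=O | intermediate (not isolated)
29 | 3-[(3R,4S)-5-hydroxy-8-methoxy-2,2-dimethyl-3,4-bis(triisopropylsilyloxy)chroman-6-yl]-5-hydroxy-6,8,8-trimethyl-2-(morpholin-4-yl)pyrano[2,3-h]chromen-4-one | Oc1c2c(c(OC)cc1-c1c(N3CCOCC3)oc3c(c1=O)c(O)c(C)c1c3C=CC(C)(C)O1)OC(C)(C)[C@H](O[Si](C(C)C)(C(C)C)C(C)C)[C@H]2O[Si](C(C)C)(C(C)C)C(C)C | intermediate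
30 | (3R,4S)-6-[5-hydroxy-6,8,8-trimethyl-2-(morpholin-4-yl)-4-oxopyrano[2,3-h]chromen-3-yl]-2,2-dimethyl-3,4-bis(triisopropylsilyloxy)-3,4-dihydro-2H-chromene-5,8-dione | O=C1C2=C(C(=O)C=C1c1c(N3CCOCC3)oc3c(c1=O)c(O)c(C)c1c3C=CC(C)(C)O1)OC(C)(C)[C@H](O[Si](C(C)C)(C(C)C)C(C)C)[C@H]2O[Si](C(C)C)(C(C)C)C(C)C | intermediate
31 | 3-[(3R,4S)-5,8-dihydroxy-2,2-dimethyl-3,4-bis(triisopropylsilyloxy)chroman-6-yl]-5-hydroxy-6,8,8-trimethyl-2-(morpholin-4-yl)pyrano[2,3-h]chromen-4-one | Oc1c2c(c(O)cc1-c1c(N3CCOCC3)oc3c(c1=O)c(O)c(C)c1c3C=CC(C)(C)O1)OC(C)(C)[C@H](O[Si](C(C)C)(C(C)C)C(C)C)[C@H]2O[Si](C(C)C)(C(C)C)C(C)C | intermediate (not isolated)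
32 | bis(triisopropylsilyl) ether of the target at the two pyran carbinols | Cc1c2c(c3oc4oc5c6c(c(O)cc5c4c(=O)c3c1O)OC(C)(C)[C@H](O[Si](C(C)C)(C(C)C)C(C)C)[C@H]6O[Si](C(C)C)(C(C)C)C(C)C)C=CC(C)(C)O2 | intermediate
33 | CNP0351839.1 | Cc1c2c(c3oc4oc5c6c(c(O)cc5c4c(=O)c3c1O)OC(C)(C)[C@H](O)[C@H]6O)C=CC(C)(C)O2 | target

**Step count and weak points**

Total: 23 steps. Longest linear sequence: 14 steps (steps 10 to 23, from 2,6-dimethoxytoluene); the tartrate branch reaches carbene 13 in 9 steps and joins at step 20.

Step 20. Insertion of the hindered, donor-substituted alkyne may be too slow after CO loss, so that the carbene decays or closes to five-membered products without taking up CO. The fallback keeps the benzannulation but makes the C1'–C3 bond afterwards. It sets out from carbene 13 and iodide 25. Carbene 13 is heated (THF, 55 °C, then air) with the small terminal alkyne 2-ethynyl-4,4,5,5-tetramethyl-1,3,2-dioxaborolane, whose boryl group should take the place of the large substituent next to the hydroxyl carbon. This should give, through the tricarbonylchromium complex F1, the aryl boronate F2. Suzuki–Miyaura coupling of F2 with iodide 25 (Pd(OAc)2, SPhos, K3PO4, dioxane/H2O, 80 °C) comes back to the route at 29.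

Step 8. The tertiary hydroxyl, flanked by a bulky silyl ether, may add too slowly to the tungsten vinylidene, so that the alkyne is lost to oligomerisation or exo closure. The fallback sets out from alkynol 9. Ruthenium-catalysed anti-Markovnikov hydration of the terminal alkyne ([CpRu(MeCN)3]PF6, 5,5'-bis(trifluoromethyl)-2,2'-bipyridine, aqueous N-methylpyrrolidone, rt) should give the aldehyde in its ring-closed form, the lactol F3. Dehydration through the anomeric mesylate (MsCl, Et3N, CH2Cl2, 0 °C to reflux) comes back to the route at dihydropyran 10.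

Step 22. The hydroquinone may be re-oxidised by air during the change to acid, or the benzylic silyl ether, activated by two ring oxygens, may ionise in warm acid before morpholine is displaced. The fallback sets out from quinone 30. The dithionite reduction is followed at once by silylation of both new phenols (TBSOTf, 2,6-lutidine, CH2Cl2, −78 °C) to the stable bis(tert-butyldimethylsilyl) ether F4. TBAF buffered with AcOH in THF at rt then frees the two phenols, the 2'-phenoxide adds to C2 and morpholine leaves as its acetate without heating. The same fluoride removes the triisopropylsilyl groups, so the sequence rejoins the route at 32, formed in the flask, and ends at 33.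

**Further compounds**

F1 | step 20 | tricarbonylchromium complex of F2 (chromium on the new benzene ring) | Oc1c2c(c(OC)cc1B1OC(C)(C)C(C)(C)O1)OC(C)(C)[C@H](O[Si](C(C)C)(C(C)C)C(C)C)[C@H]2O[Si](C(C)C)(C(C)C)C(C)C.O=C=[Cr](=C=O)=C=O
F2 | step 20 | (3R,4S)-8-methoxy-2,2-dimethyl-6-(4,4,5,5-tetramethyl-1,3,2-dioxaborolan-2-yl)-3,4-bis(triisopropylsilyloxy)chroman-5-ol | Oc1c2c(c(OC)cc1B1OC(C)(C)C(C)(C)O1)OC(C)(C)[C@H](O[Si](C(C)C)(C(C)C)C(C)C)[C@H]2O[Si](C(C)C)(C(C)C)C(C)C
F3 | step 8 | (4S,5R)-6,6-dimethyl-4,5-bis(triisopropylsilyloxy)oxan-2-ol (anomer mixture) | C1C(O)OC(C)(C)[C@H](O[Si](C(C)C)(C(C)C)C(C)C)[C@H]1O[Si](C(C)C)(C(C)C)C(C)C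
F4 | step 22 | bis(tert-butyldimethylsilyl) ether of hydroquinone 31 at O2' and O5' | CC(C)(C)[Si](C)(C)Oc1c2c(c(O[Si](C)(C)C(C)(C)C)cc1-c1c(N3CCOCC3)oc3c(c1=O)c(O)c(C)c1c3C=CC(C)(C)O1)OC(C)(C)[C@H](O[Si](C(C)C)(C(C)C)C(C)C)[C@H]2O[Si](C(C)C)(C(C)C)C(C)C
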